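Fraction of the charge per day is the unit in which these runs read best, and two rates in that unit carry the argument.

| setting | spring | noon | flask |
|---|---|---|---|
| solid substrate | 0.010 M | 0.010 M | 0.010 M |
| reagent | 0.67 equiv | 1.5 equiv | 1.00 equiv |
| remark | run made earlier | run made earlier |  |
| time |  |  | 12 d |

| run | time / d | solid substrate / % | mono adduct / % |
|---|---|---|---|
| spring | 0.625 | 96.5 | 0.6 |
| spring | 0.833 | 94.9 | 0.6 |
| spring | 1.25 | 93.3 | 0.5 |
| spring | 2.08 | 89.8 | 1.1 |
| spring | 3.00 | 86.1 | 1.1 |
| spring | 5.00 | 79.1 | 1.9 |
| spring | 8.00 | 70.8 | 2.1 |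
| noon | 0.417 | 97.5 | 0 |
| noon | 1.04 | 94.1 | 1.4 |
| noon | 2.08 | 89.5 | 0.8 |
| noon | 3.00 | 84.4 | 1.3 |
| noon | 4.00 | 79.7 | 1.0 |
| noon | 6.00 | 71.5 | 1.8 |
| noon | 8.00 | 63.6 | 1.5 |

(scatter of a reading: 0.3 percentage points)

- how much solid substrate there is at 12 d, in percent of the solid substrate charged (only what is still solid)
- how much mono adduct there is at 12 d, in percent of the solid substrate charged
- how much bis adduct there is at 12 d, in percent of the solid substrate charged

- solid, in amounts per volume of the solution: solid substrate
- at the start none of the solid substrate is in solution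

The start rate comes first. The spring run loses 0.0536 d⁻¹ of its solid up to 1.25 d and the noon run 0.0567 d⁻¹ up to 1.04 d, a change far smaller than the 2.24-fold step in reagent. A start this indifferent to reagent reads as going into solution, the rate-limiting step of this first stretch of both runs. Over the last readings the solid slows, to 0.0277 d⁻¹ in the spring run and 0.0395 d⁻¹ in the noon run, and now more reagent gives a faster loss.

In reagent, the flask lies 0.398 of the way from spring to noon. Its late rate, the solid's loss per day after the early stretch, read between the two runs, is 0.0324 d⁻¹, which is 0.587 of the mean start rate of the two runs. Interpolated solid at 8.00 d is 67.9 %, so the reckoning made here, an estimate with the late rate held up to 12 d, ends at 55.0 %. The forecast, which differs, says 57.5 % solid, 2.5 % mono adduct and 37 % bis adduct, with “dissolved unreacted substrate perhaps 3%”.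

The flask gives 55.5 % solid, 2.04 % mono adduct and 31.3 % bis adduct.

    starting material + reagent → mono adduct (k = 6.30 M⁻¹ h⁻¹)
    reagent + mono adduct → bis adduct (k = 12.0 M⁻¹ h⁻¹)
    solid substrate ⇌ starting material, rate k3*(cs3 - [starting material]) while solid is left; crystals form when [starting material] > cs3 (solubility = 0.670 mM, k = 0.0410 h⁻¹)
    starting material ⇌ dormant form (K = 1.80, k = 0.240 h⁻¹)

At 12.0 d, starting material and dormant form together hold 11.2 % of the charge, more than the forecast's 3 %. The late rate, taken past the noon run to the neighbour flask with 1.70 equiv, is 0.0424 d⁻¹ and by the same estimate leaves 44.9 % solid, and that neighbour flask holds 46.0 % solid.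

(The data were generated by integration with constants of no real substance; noise was put on by code.)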